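**Retrosynthetic overview**

- Ester C–O bond last: target ⇒ eudesm-4(15)-en-6α-ol + (E)-4-acetoxycinnamic acid.
- C4=CH2 ⇒ C4 ketone (Wittig under equilibrating conditions, which also turns the cis ring fusion into the trans one); the β-hydroxy ketone ⇒ fused isoxazoline (N–O hydrogenolysis).
- Key disconnection: isoxazoline ⇒ nitrile oxide on a three-carbon tether at C10 of a cyclohex-2-ene; one intramolecular (3+2) cycloaddition closes ring A and the isoxazoline ring together and fixes C5 and O–C6.
- Quaternary C10 ⇒ cis-piperitol picolinate + acetal Grignard reagent (copper-catalysed anti-SN2′); cis-piperitol ⇒ (S)-piperitone ⇒ (−)-menthone.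
- Ring order: ring B comes ready-made from (−)-menthone (its C2 becomes C7); ring A and the isoxazoline ring form in the same operation; the isoxazoline is opened afterwards.

Assumption: eudesmane numbering (C1–C15; β = face of the C10 methyl group) is used for the bicyclic compounds, and (−)-menthone is an isomenthone-free grade, because its C2 centre becomes C7 of the target.

**Route**

Step 1
Reactants: 1 (−)-menthone [(2S,5R)-5-methyl-2-(propan-2-yl)cyclohexan-1-one]
Product: 3 (S)-piperitone [(6S)-3-methyl-6-(propan-2-yl)cyclohex-2-en-1-one], via silyl enol ether 2 (not isolated)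
Conditions: LiN(i-Pr)2, THF, −78 °C, then Me3SiCl; then Pd(OAc)2 (10 mol %), O2 (1 atm), DMSO, rt
Reagents that add atoms: none
Why: Kinetic deprotonation at the unhindered C6 methylene and silylation, followed by a Saegusa–Ito dehydrogenation (O2-recycled Pd(OAc)2), puts the double bond between C6 and the methyl-bearing carbon, and the isopropyl-bearing stereocentre is never enolised, so it is kept as the future C7.

Step 2
Reactants: 3 (S)-piperitone
Product: 4 cis-piperitol [(1R,6S)-3-methyl-6-(propan-2-yl)cyclohex-2-en-1-ol]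
Conditions: LiBH(s-Bu)3, THF, −78 °C; then H2O2, aq. NaOH
Reagents that add atoms: none
Why: 1,2-Reduction of the β,β-disubstituted enone by the bulky borohydride (equatorial hydride delivery, as in menthone → neomenthol) gives the pseudo-axial alcohol cis to the neighbouring isopropyl group, i.e. the β C–O bond needed for the anti displacement.

Step 3
Reactants: 4 cis-piperitol
Product: 5 cis-piperityl picolinate [(1R,6S)-3-methyl-6-(propan-2-yl)cyclohex-2-en-1-yl pyridine-2-carboxylate]
Conditions: picolinic acid, DCC, DMAP (cat.), CH2Cl2, 0 °C → rt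
Reagents that add atoms: pyridine-2-carboxylic acid, OC(=O)c1ccccn1
Why: Steglich esterification acylates the allylic alcohol with retention and installs a picolinate, a leaving group that chelates magnesium and directs γ-attack.

Step 4
Reactants: 5 cis-piperityl picolinate; 6 2-(3-chloropropyl)-1,3-dioxolane
Product: 8 2-{3-[(1R,4S)-1-methyl-4-(propan-2-yl)cyclohex-2-en-1-yl]propyl}-1,3-dioxolane, via Grignard reagent 7 (not isolated)
Conditions: 6, Mg, THF, 50 °C; then 5, CuBr·SMe2 (30 mol %), THF, −40 → 0 °C
Reagents that add atoms: none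
Why: Copper-catalysed anti-SN2′ allylic substitution of the picolinate by the alkyl Grignard reagent delivers the chain to the methyl-bearing γ-carbon on the face opposite to the leaving group, which creates the quaternary C10 (chain α, CH3 β, cis to i-Pr) by 1,3-chirality transfer and moves the alkene to C5=C6.

Step 5
Reactants: 8 dioxolane
Product: 10 aldoxime of 4-[(1R,4S)-1-methyl-4-(propan-2-yl)cyclohex-2-en-1-yl]butanal, via aldehyde 9 (not isolated)
Conditions: NH2OH·HCl, THF/H2O, 60 °C; then NaOAc, rt
Reagents that add atoms: hydroxylamine hydrochloride, Cl.NO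
Why: Acid released from the hydroxylamine salt hydrolyses the dioxolane and the aldehyde condenses to the aldoxime (acetal hydrolysis and oxime formation), with no stereocentre involved.

Step 6
Reactants: 10 aldoxime
Product: 13 cis-fused tricyclic isoxazoline, via hydroximoyl chloride 11 (not isolated), via nitrile oxide 12 (not isolated)
Conditions: aq. NaOCl, CH2Cl2, 0 °C → rt, slow addition at 0.01 M
Reagents that add atoms: none
Why: Intramolecular nitrile oxide–alkene (3+2) cycloaddition: hypochlorite converts the aldoxime through the hydroximoyl chloride into the nitrile oxide, whose tether on the α face of C10 forces suprafacial addition to the α face of C5=C6, so ring A and the isoxazoline close together with C4 bonded to C5 (H-5 β, cis fusion) and oxygen on C6 α as in the target.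

Step 7
Reactants: 13 isoxazoline
Product: 15 cis-fused ketol (6α-hydroxy-5β-H-15-noreudesman-4-one), via hydroxy imine 14 (not isolated)
Conditions: H2 (1 atm), Ni (Raney type), B(OH)3, MeOH/H2O (5:1), rt
Reagents that add atoms: water, O
Why: Hydrogenolysis of the N–O bond over nickel buffered with boric acid and hydrolysis of the resulting β-hydroxy imine (the standard unmasking of an isoxazoline to an aldol) gives the ketol without epimerisation at C5 or loss of the C6 hydroxyl.

Step 8
Reactants: 15 cis-fused ketol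
Product: 16 triethylsilyl ether of 15
Conditions: Et3SiOTf, 2,6-lutidine, CH2Cl2, −78 → 0 °C
Reagents that add atoms: triethylsilyl trifluoromethanesulfonate, CC[Si](CC)(CC)OS(=O)(=O)C(F)(F)F
Why: Silyl ether formation with a silyl triflate and a hindered pyridine base protects the C6 hydroxyl with retention, so that no alkoxide (retro-aldol) is present in the basic olefination.

Step 9
Reactants: 16 triethylsilyl ether
Product: 19 (5S,6S,7S,10R)-eudesm-4(15)-en-6-ol, via trans-fused ketone silyl ether 17 (not isolated), via junenol-type silyl ether 18 (not isolated)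
Conditions: Ph3PCH3Br, KOt-Bu, toluene, 90 °C; then Bu4NF, THF, rt
Reagents that add atoms: methyltriphenylphosphonium bromide, C[P+](c1ccccc1)(c1ccccc1)c1ccccc1.[Br-]
Why: Wittig methylenation under equilibrating conditions: the basic ylide epimerises C5 through the C4 enolate and the trans-fused ketone 17 (all three ring B substituents equatorial) is expected to be methylenated faster, by analogy with 10-methyl-1-decalones (Curtin–Hammett), which sets H-5 α, and fluoride then cleaves the silyl ether.

Step 10
Reactants: 19 (5S,6S,7S,10R)-eudesm-4(15)-en-6-ol; 20 (E)-4-acetoxycinnamic acid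
Product: 22 (5S,6S,7S,10R)-eudesm-4(15)-en-6-yl (E)-3-(4-hydroxyphenyl)prop-2-enoate (CNP0321375.1), via acetate-protected ester 21 (not isolated)
Conditions: DCC, DMAP, CH2Cl2, 0 °C → rt; then pyrrolidine, 0 °C
Reagents that add atoms: none
Why: Steglich esterification of the equatorial C6 alcohol with the E-configured acid proceeds with retention at C6 and at the alkene, and the aryl acetate is then removed by chemoselective aminolysis with pyrrolidine, which is far faster than attack on the hindered alkyl cinnamate.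

**Compound list**

1 | (−)-menthone, (2S,5R)-5-methyl-2-(propan-2-yl)cyclohexan-1-one | CC(C)[C@@H]1CC[C@@H](C)CC1=O | starting material
2 | trimethyl{[(3R,6S)-3-methyl-6-(propan-2-yl)cyclohex-1-en-1-yl]oxy}silane | CC(C)[C@@H]1CC[C@@H](C)C=C1O[Si](C)(C)C | intermediate
3 | (S)-piperitone, (6S)-3-methyl-6-(propan-2-yl)cyclohex-2-en-1-one | CC(C)[C@@H]1CCC(C)=CC1=O | intermediate
4 | cis-piperitol, (1R,6S)-3-methyl-6-(propan-2-yl)cyclohex-2-en-1-ol (OH cis to i-Pr) | CC1=C[C@H](O)[C@H](C(C)C)CC1 | intermediate
5 | (1R,6S)-3-methyl-6-(propan-2-yl)cyclohex-2-en-1-yl pyridine-2-carboxylate | CC1=C[C@H](OC(=O)c2ccccn2)[C@H](C(C)C)CC1 | intermediate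
6 | 2-(3-chloropropyl)-1,3-dioxolane | ClCCCC1OCCO1 | starting material
7 | [3-(1,3-dioxolan-2-yl)propyl]magnesium chloride | Cl[Mg]CCCC1OCCO1 | intermediate
8 | 2-{3-[(1R,4S)-1-methyl-4-(propan-2-yl)cyclohex-2-en-1-yl]propyl}-1,3-dioxolane (CH3 cis to i-Pr) | O1CCOC1CCC[C@]2(C)CC[C@@H](C(C)C)C=C2 | intermediate
9 | 4-[(1R,4S)-1-methyl-4-(propan-2-yl)cyclohex-2-en-1-yl]butanal | O=CCCC[C@]1(C)CC[C@@H](C(C)C)C=C1 | intermediate
10 | oxime of 9 (E/Z mixture) | ON=CCCC[C@]1(C)CC[C@@H](C(C)C)C=C1 | intermediate
11 | N-hydroxy-4-[(1R,4S)-1-methyl-4-(propan-2-yl)cyclohex-2-en-1-yl]butanimidoyl chloride | ON=C(Cl)CCC[C@]1(C)CC[C@@H](C(C)C)C=C1 | intermediate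
12 | 4-[(1R,4S)-1-methyl-4-(propan-2-yl)cyclohex-2-en-1-yl]butanenitrile oxide | [O-][N+]#CCCC[C@]1(C)CC[C@@H](C(C)C)C=C1 | intermediate
13 | tricyclic Δ2-isoxazoline: C4=N–O–C6 bridge over C5 of a cis-fused 15-noreudesmane (H-5 β, O-6 α, i-Pr-7 β, CH3-10 β) | O1N=C2CCC[C@]3(C)CC[C@@H](C(C)C)[C@H]1[C@H]23 | intermediate
14 | 6α-hydroxy-5β-H-15-noreudesman-4-imine | N=C1CCC[C@]2(C)CC[C@@H](C(C)C)[C@H](O)[C@H]12 | intermediate
15 | 6α-hydroxy-5β-H-15-noreudesman-4-one (cis-fused ketol) | O=C1CCC[C@]2(C)CC[C@@H](C(C)C)[C@H](O)[C@H]12 | intermediate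
16 | 6α-(triethylsilyloxy)-5β-H-15-noreudesman-4-one | O=C1CCC[C@]2(C)CC[C@@H](C(C)C)[C@H](O[Si](CC)(CC)CC)[C@H]12 | intermediate
17 | 6α-(triethylsilyloxy)-5α-H-15-noreudesman-4-one (trans-fused) | O=C1CCC[C@]2(C)CC[C@@H](C(C)C)[C@H](O[Si](CC)(CC)CC)[C@@H]12 | intermediate
18 | triethylsilyl ether of (5S,6S,7S,10R)-eudesm-4(15)-en-6-ol | C=C1CCC[C@]2(C)CC[C@@H](C(C)C)[C@H](O[Si](CC)(CC)CC)[C@@H]12 | intermediate
19 | (5S,6S,7S,10R)-eudesm-4(15)-en-6-ol (junenol skeleton; 5α-H, 6α-OH, 7β-i-Pr, 10β-CH3) | C=C1CCC[C@]2(C)CC[C@@H](C(C)C)[C@H](O)[C@@H]12 | intermediate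
20 | (E)-4-acetoxycinnamic acid | CC(=O)Oc1ccc(/C=C/C(=O)O)cc1 | starting material
21 | (5S,6S,7S,10R)-eudesm-4(15)-en-6-yl (E)-3-(4-acetoxyphenyl)prop-2-enoate | C=C1CCC[C@]2(C)CC[C@@H](C(C)C)[C@H](OC(=O)/C=C/c3ccc(OC(C)=O)cc3)[C@@H]12 | intermediate
22 | (5S,6S,7S,10R)-eudesm-4(15)-en-6-yl (E)-3-(4-hydroxyphenyl)prop-2-enoate | C=C1CCC[C@]2(C)CC[C@@H](C(C)C)[C@H](OC(=O)/C=C/c3ccc(O)cc3)[C@@H]12 | target

**Step count and risks**

Total step count: 10. Longest linear sequence: 10 (1 → 22); 6 and 20 are bought.

Steps most likely to fail: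

Step 4. The Grignard reagent has to attack a fully substituted γ-carbon, so direct α-substitution or no reaction are the likely failures. The fallback sets out from 3 and comes back at 9, replacing the substitution by a sigmatropic rearrangement. NaBH4/CeCl3·7H2O reduction of 3 gives trans-piperitol F1, whose C–O bond is on the α face. Johnson–Claisen rearrangement (MeC(OEt)3, cat. EtCO2H, 140 °C) transfers the new C–C bond suprafacially to the α face of C10 and gives ethyl ester F2. LiAlH4 gives alcohol F3, I2/PPh3/imidazole gives iodide F4, and LiCH2CN (MeCN, LiN(i-Pr)2, THF, −78 °C) gives nitrile F5. i-Bu2AlH followed by aqueous acid gives aldehyde 9, which is oximated as in the second stage of step 5.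

Step 6. The nitrile oxide may dimerise to a furoxan faster than it adds to the hindered cis alkene next to the quaternary carbon. The fallback sets out from 8 and comes back at 15, using a dipole that cannot dimerise. Aqueous HCl hydrolysis gives 9, here isolated. Condensation with N-benzylhydroxylamine gives N-benzyl nitrone F6, which in toluene at 110 °C undergoes intramolecular nitrone–alkene cycloaddition (same α-face delivery) to N-benzyl isoxazolidine F7. H2 over Pd(OH)2/C cleaves N–O and N–benzyl to give amino alcohol F8. Transamination with 3,5-di-tert-butyl-1,2-benzoquinone and then aqueous oxalic acid gives ketol 15.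

Step 9. The cis ketone may be methylenated before it epimerises, or the C4 enolate may expel the silyloxide. The fallback sets out from 15 and comes back at 19, separating epimerisation from olefination and dropping the silyl group. K2CO3 in MeOH at rt equilibrates 15 (enolisation or retro-aldol/aldol) towards the all-equatorial trans-fused ketol F9. Non-basic methylenation with Zn, CH2Br2 and TiCl4, which tolerates the free hydroxyl and does not epimerise C5, then gives 19 directly.

**Further compounds**

F1 | step 4 | trans-piperitol, (1S,6S)-3-methyl-6-(propan-2-yl)cyclohex-2-en-1-ol | CC1=C[C@@H](O)[C@H](C(C)C)CC1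
F2 | step 4 | ethyl 2-[(1S,4S)-1-methyl-4-(propan-2-yl)cyclohex-2-en-1-yl]acetate | CCOC(=O)C[C@]1(C)CC[C@@H](C(C)C)C=C1
F3 | step 4 | 2-[(1S,4S)-1-methyl-4-(propan-2-yl)cyclohex-2-en-1-yl]ethan-1-ol | OCC[C@]1(C)CC[C@@H](C(C)C)C=C1
F4 | step 4 | (1S,4S)-1-(2-iodoethyl)-1-methyl-4-(propan-2-yl)cyclohex-2-ene | ICC[C@]1(C)CC[C@@H](C(C)C)C=C1
F5 | step 4 | 4-[(1R,4S)-1-methyl-4-(propan-2-yl)cyclohex-2-en-1-yl]butanenitrile | N#CCCC[C@]1(C)CC[C@@H](C(C)C)C=C1
F6 | step 6 | N-benzyl nitrone of aldehyde 9 | [O-][N+](Cc1ccccc1)=CCCC[C@]2(C)CC[C@@H](C(C)C)C=C2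
F7 | step 6 | N-benzyl isoxazolidine: C4(H)–N(Bn)–O–C6 bridge over C5 of a cis-fused 15-noreudesmane (N-4 α, H-5 β, O-6 α) | O1N(Cc4ccccc4)[C@@H]2CCC[C@]3(C)CC[C@@H](C(C)C)[C@H]1[C@H]23
F8 | step 6 | 4α-amino-5β-H-15-noreudesman-6α-ol | N[C@@H]1CCC[C@]2(C)CC[C@@H](C(C)C)[C@H](O)[C@H]12
F9 | step 9 | 6α-hydroxy-5α-H-15-noreudesman-4-one (trans-fused ketol) | O=C1CCC[C@]2(C)CC[C@@H](C(C)C)[C@H](O)[C@@H]12
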